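A small charge of solid second end groups, 27.5 mM, goes into blue, ochre, teal, violet and red alike, with a different charge of first end groups in each, and I want the links each flask holds at the end.

| flask | first end groups | solid second end groups | remark | time |
|---|---|---|---|---|
| south | 9.3 mM | 27.5 mM | run made earlier |  |
| west | 170 mM | 27.5 mM | run made earlier |  |
| blue | 15 mM | 27.5 mM |  | 20 h |
| ochre | 25 mM | 27.5 mM |  | 20 h |
| teal | 50 mM | 27.5 mM |  | 20 h |
| violet | 100 mM | 27.5 mM |  | 20 h |
| red | 200 mM | 27.5 mM |  | 20 h |

1. [links] at the end for blue, ochre, teal, violet, red, in this order
2. how that number moves from the first to the last of them (hardly changes / rises all the way / falls all the way / falls, then rises / rises, then falls)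

| run | time / h | links / % | first end groups / % |
|---|---|---|---|
| south | 0.833 | 1.8 | 96.2 |
| south | 1.33 | 4.2 | 91.6 |
| south | 2.00 | 8.9 | 85.4 |
| south | 3.00 | 17.1 | 74.9 |
| south | 4.00 | 25.8 | 64.0 |
| south | 6.00 | 42.9 | 45.0 |
| south | 10.0 | 64.4 | 19.9 |
| west | 1.33 | 1.0 | 95.0 |
| west | 3.00 | 3.3 | 89.0 |
| west | 4.00 | 5.2 | 85.1 |
| west | 6.00 | 4.6 | 83.9 |
| west | 8.00 | 5.2 | 83.8 |
| west | 10.0 | 5.2 | 84.0 |

(standard deviation of a reading: 0.5 percentage points)

- the numbers in the tables scatter with a standard deviation of 0.5 percentage points
- at the start none of the solid second end groups is in solution
- "hardly changes" means that all values lie within two and a half points (for a concentration: within two and a half percent of the largest)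

The two earlier runs have the same solid charge, but south is charged with 9.3 mM of first end groups and west with 170 mM, and their readings part early: at 4.00 h south shows links at 25.8 % and west at 5.2 %. West stops: by 10.0 h it has lost 27.2 mM of first end groups, which is close to its solid charge, so I read one second end group as spent per first end group lost, and the solid second end groups as the limiting reagent there. South, charged with 9.3 mM, has lost 7.45 mM by 10.0 h, far below its solid charge, and its first end groups are still falling, so nothing in the readings has stopped it.

The balance of the solid gives the number I carry. For violet the solid charge over the first-end-group charge is 27.5 %, and this ratio, which I call the ceiling, is the largest share of its first end groups a flask can lose. West's ceiling is 16.2 % and south's is 296 %, which is above one whole charge. So I reckon that violet keeps 72.5 % of its first end groups. West's links took 8.84 mM, about a third of its solid, so at high charge links are a part of a fixed budget, while at low charge they cannot pass the first end groups charged.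

The forecast gives 11.4 mM, 18 mM, 18 mM, 12.5 mM and 7.5 mM, a row that rises, then falls, on the ground that “each solid group consumes one first end group, and the run ends when the solid is exhausted”.

The flasks give 11.3 mM, 16.4 mM, 17.2 mM, 14.0 mM and 6.56 mM, a row that rises, then falls.

    solid second end groups ⇌ second end groups, rate k1*(cs1 - [second end groups]) while solid is left; crystals form when [second end groups] > cs1 (solubility = 25.0 mM, k = 0.290 h⁻¹)
    first end groups + second end groups → links (k = 9.10 M⁻¹ h⁻¹)
    first end groups + second end groups → rings, rate k3*[first end groups] as long as [second end groups] is above zero (k = 0.0270 h⁻¹)
    second end groups → decomposed reagent (k = 0.00670 h⁻¹)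

Violet keeps 73 % of its first end groups against the 72.5 % of its ceiling, and red, with 0 % of its solid second end groups left, keeps 86 % against 86.2 %. In blue, whose first end groups are down to 5.5 %, the step to links uses first end groups 3.6 times as fast as the step to rings at 2.53 h, and at 20.0 h the flask holds links at 75.4 % against rings at 19.1 %.

The readings are calculated on assumed constants; the scatter is artificial.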